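**Plan**

1. Numbering: lactone O1, C2 (C=O), C3 (bears the 4-hydroxy-3-methoxybenzyl group), C4 (bears the 4-hydroxy-3,5-dimethoxybenzyl group), C5 (OCH2). The retrosynthesis cuts O1–C2 (lactonisation of a γ-hydroxy ester), then C4–CH2(aryl), then C3–CH2(aryl).
2. Enabling feature: the benzyl group on C4 ends in a 4-hydroxy-3,5-dimethoxyphenyl ring, which is the aromatised form of a 2,6-dimethoxy para-quinone methide. C4 is the alpha carbon of an aldehyde when C5 is held at the aldehyde level, so an enamine can attack the exocyclic CH2 and form the C4–CH2 bond.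
3. Forward: a guaiacyl-type benzyl bromide alkylates methyl pent-4-enoate (C3–CH2 bond), and alkene cleavage unveils the C5 aldehyde. A syringyl sulfone releases the quinone methide, which is joined to the aldehyde at C4. Reduction and lactonisation then close the γ-lactone, the only ring that is built, after the chain is complete.
4. Stereochemistry: C4 (R) comes from the (R)-diphenylprolinol silyl ether catalyst. C3 (R) comes from base equilibration to the trans lactone, so the ester-bearing centre is carried racemic until then.
5. The single benzyl ether is removed last by hydrogenolysis.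

Key step: step 5

Remark on the chemistry: the sense of induction (R catalyst for 4R) is assigned from the steric shielding model of diarylprolinol silyl ether enamines; compounds 1, 3 and 6 are taken as commercial.

**Route**

Step 1
Reactants: 1 4-benzyloxy-3-methoxybenzyl alcohol
Product: 2 4-benzyloxy-3-methoxybenzyl bromide
Conditions: PBr3 (0.4 equiv), Et2O, 0 °C
Reagents that add atoms: phosphorus tribromide, BrP(Br)Br
Why: PBr3 turns the electron-rich benzylic alcohol into the bromide by SN2 displacement of the activated phosphite ester (alcohol-to-bromide substitution), the aryl ethers being inert at 0 °C; the bromide is used without storage.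

Step 2
Reactants: 3 methyl pent-4-enoate; 2 4-benzyloxy-3-methoxybenzyl bromide
Product: 4 methyl 2-(4-benzyloxy-3-methoxybenzyl)pent-4-enoate (racemic)
Conditions: LiN(iPr)2 (LDA, 1.15 equiv), THF, −78 °C; then 2 (0.9 equiv), −78 to 0 °C
Reagents that add atoms: none
Why: SN2 alkylation of the lithium ester enolate by the reactive benzylic bromide, with the enolate in slight excess to limit a second alkylation; the new centre is made racemic on purpose because it becomes the epimerisable lactone C3.

Step 3
Reactants: 4 methyl 2-(4-benzyloxy-3-methoxybenzyl)pent-4-enoate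
Product: 5 methyl 2-(4-benzyloxy-3-methoxybenzyl)-4-oxobutanoate (racemic)
Conditions: K2OsO4·2H2O (2 mol%), NaIO4 (4 equiv), 2,6-lutidine (2 equiv), 1,4-dioxane/H2O 3:1, rt
Reagents that add atoms: osmium tetroxide (formed from K2OsO4·2H2O and NaIO4), O=[Os](=O)(=O)=O; sodium periodate, [Na+].[O-]I(=O)(=O)=O
Why: Lemieux–Johnson oxidation, in which catalytic OsO4 dihydroxylates the only alkene and NaIO4 cleaves the diol to the aldehyde while 2,6-lutidine suppresses over-oxidation; ester, benzyl ether and arene should be untouched.

Step 4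
Reactants: 6 4-hydroxy-3,5-dimethoxybenzyl alcohol
Product: 7 2,6-dimethoxy-4-[(4-methylphenyl)sulfonylmethyl]phenol
Conditions: TolSO2Na (sodium 4-methylbenzenesulfinate, 1.5 equiv), HCO2H/H2O 1:1, rt
Reagents that add atoms: sodium 4-methylbenzenesulfinate, Cc1ccc(cc1)S(=O)[O-].[Na+]
Why: acid ionises the para-hydroxybenzylic alcohol to its protonated quinone methide, which the soft sulfinate captures at sulfur (SN1-type sulfone formation from an activated benzylic alcohol), giving a crystalline, storable quinone methide precursor with the phenol left free.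

Step 5
Reactants: 5 methyl 2-(4-benzyloxy-3-methoxybenzyl)-4-oxobutanoate (racemic); 7 2,6-dimethoxy-4-[(4-methylphenyl)sulfonylmethyl]phenol
Product: 9 methyl (3R)-2-(4-benzyloxy-3-methoxybenzyl)-3-formyl-4-(4-hydroxy-3,5-dimethoxyphenyl)butanoate (both C2 epimers), via syringyl quinone methide 8 (not isolated)
Conditions: (R)-2-[diphenyl(trimethylsilyloxy)methyl]pyrrolidine (20 mol%), powdered Na2CO3 (1.5 equiv), 7 (1.3 equiv) added in portions, CH2Cl2, 0 °C; pH 7 buffer work-up, crude 9 used at once
Reagents that add atoms: none
Why: Proposed new method: Na2CO3 deprotonates the phenol of 7 and 1,6-elimination of 4-methylbenzenesulfinate releases the transient quinone methide 8, while the pyrrolidine catalyst condenses with the formyl group of 5 to the E-enamine, whose alpha carbon adds to the unsubstituted exocyclic CH2 of 8; rearomatisation to the syringyl phenolate makes the addition irreversible and hydrolysis of the iminium ion returns the catalyst. The closest known reaction type is the diarylprolinol silyl ether catalysed enantioselective 1,6-addition of aldehydes to isolable 2,6-di-tert-butyl para-quinone methides that carry an aryl group on the exocyclic carbon; new here is the fleeting, exocyclic-unsubstituted dimethoxy quinone methide released in the flask from a sulfone. No ring closes. The one new stereocentre (C3 of 9, the later lactone C4) should be set R by the catalyst: in the anti E-enamine the (R)-diphenyl(silyloxy)methyl arm blocks one face and 8 adds to the other, the same facial sense as in enamine Michael additions with this catalyst class once the CIP order of the substituents is taken into account. The step needs catalyst control over the adjacent racemic ester-bearing centre, which is expected because these catalysts override a beta stereocentre in branched aldehydes, and it needs C-alkylation of the enamine over N-alkylation of the free catalyst, which slow base-triggered release of 8 from the sulfone reservoir should secure; the exocyclic carbon of 8 is not stereogenic, so no further diastereocontrol is required.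

Step 6
Reactants: 9 methyl (3R)-2-(4-benzyloxy-3-methoxybenzyl)-3-formyl-4-(4-hydroxy-3,5-dimethoxyphenyl)butanoate
Product: 11 (4R)-3-(4-benzyloxy-3-methoxybenzyl)-4-(4-hydroxy-3,5-dimethoxybenzyl)oxolan-2-one (mixture of C3 epimers), via hydroxy ester 10 (not isolated)
Conditions: NaBH4 (2 equiv), MeOH, 0 °C; then p-TsOH·H2O (10 mol%), CH2Cl2, rt
Reagents that add atoms: none
Why: borohydride reduces the aldehyde chemoselectively beside the methyl ester (done at once so that the formyl-bearing centre cannot enolise), and acid-catalysed intramolecular transesterification of the γ-hydroxy ester closes the five-membered lactone with loss of methanol; C4 keeps its R configuration.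

Step 7
Reactants: 11 (4R)-3-(4-benzyloxy-3-methoxybenzyl)-4-(4-hydroxy-3,5-dimethoxybenzyl)oxolan-2-one (C3 epimers)
Product: 12 (3R,4R)-3-(4-benzyloxy-3-methoxybenzyl)-4-(4-hydroxy-3,5-dimethoxybenzyl)oxolan-2-one
Conditions: DBU (2 equiv), toluene, 80 °C, under argon; dilute HCl wash
Reagents that add atoms: none
Why: DBU reversibly forms the lactone enolate and reprotonation equilibrates C3 (thermodynamic epimerisation) towards the trans-3,4-dibenzyl lactone, so the fixed 4R centre dictates 3R; C4 carries no acidic hydrogen and should not be touched.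

Step 8
Reactants: 12 (3R,4R)-3-(4-benzyloxy-3-methoxybenzyl)-4-(4-hydroxy-3,5-dimethoxybenzyl)oxolan-2-one
Product: 13 (3R,4R)-4-(4-hydroxy-3,5-dimethoxybenzyl)-3-(4-hydroxy-3-methoxybenzyl)oxolan-2-one (target)
Conditions: H2 (1 atm), Pd/C (10 wt% Pd on carbon), EtOAc/MeOH, rt
Reagents that add atoms: none
Why: catalytic hydrogenolysis cleaves the benzyl aryl ether to the free phenol and toluene under neutral conditions that should leave the lactone, the methyl ethers and both stereocentres unchanged.

**Compound list**

1 | 4-benzyloxy-3-methoxybenzyl alcohol | COc1cc(CO)ccc1OCc1ccccc1 | starting material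
2 | 4-benzyloxy-3-methoxybenzyl bromide | COc1cc(CBr)ccc1OCc1ccccc1 | intermediate
3 | methyl pent-4-enoate | C=CCCC(=O)OC | starting material
4 | methyl 2-(4-benzyloxy-3-methoxybenzyl)pent-4-enoate (racemic) | C=CCC(Cc1ccc(OCc2ccccc2)c(OC)c1)C(=O)OC | intermediate
5 | methyl 2-(4-benzyloxy-3-methoxybenzyl)-4-oxobutanoate (racemic) | COC(=O)C(CC=O)Cc1ccc(OCc2ccccc2)c(OC)c1 | intermediate
6 | 4-hydroxy-3,5-dimethoxybenzyl alcohol | OCc1cc(OC)c(O)c(OC)c1 | starting material
7 | 2,6-dimethoxy-4-[(4-methylphenyl)sulfonylmethyl]phenol | COc1cc(CS(=O)(=O)c2ccc(C)cc2)cc(OC)c1O | intermediate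
8 | 2,6-dimethoxy-4-methylidenecyclohexa-2,5-dien-1-one (syringyl quinone methide; formed in the flask, not isolated) | C=C1C=C(OC)C(=O)C(OC)=C1 | intermediate
9 | methyl (3R)-2-(4-benzyloxy-3-methoxybenzyl)-3-formyl-4-(4-hydroxy-3,5-dimethoxyphenyl)butanoate (both C2 epimers) | COC(=O)C(Cc1ccc(OCc2ccccc2)c(OC)c1)[C@H](C=O)Cc1cc(OC)c(O)c(OC)c1 | intermediate
10 | methyl (3R)-2-(4-benzyloxy-3-methoxybenzyl)-4-(4-hydroxy-3,5-dimethoxyphenyl)-3-(hydroxymethyl)butanoate (both C2 epimers; formed in the flask, not isolated) | COC(=O)C(Cc1ccc(OCc2ccccc2)c(OC)c1)[C@H](CO)Cc1cc(OC)c(O)c(OC)c1 | intermediate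
11 | (4R)-3-(4-benzyloxy-3-methoxybenzyl)-4-(4-hydroxy-3,5-dimethoxybenzyl)oxolan-2-one (3R and 3S epimers) | COc1cc(CC2C(=O)OC[C@@H]2Cc2cc(OC)c(O)c(OC)c2)ccc1OCc1ccccc1 | intermediate
12 | (3R,4R)-3-(4-benzyloxy-3-methoxybenzyl)-4-(4-hydroxy-3,5-dimethoxybenzyl)oxolan-2-one | COc1cc(C[C@H]2C(=O)OC[C@@H]2Cc2cc(OC)c(O)c(OC)c2)ccc1OCc1ccccc1 | intermediate
13 | (3R,4R)-4-(4-hydroxy-3,5-dimethoxybenzyl)-3-(4-hydroxy-3-methoxybenzyl)oxolan-2-one | COc1cc(C[C@H]2C(=O)OC[C@@H]2Cc2cc(OC)c(O)c(OC)c2)ccc1O | target

**Step count and risks**

Total steps: 8. Longest linear sequence: 7 steps (1 → 2 → 4 → 5 → 9 → 11 → 12 → 13; step 4 is a one-step side branch).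

Steps most likely to fail:

Step 5. The catalyst nitrogen may be alkylated by the quinone methide, the quinone methide may oligomerise before it meets the enamine, or facial control may weaken in the mismatched pairing with one enantiomer of the racemic aldehyde. The fallback uses known chemistry, sets out from bromide 2 and comes back to the route at 13. Stobbe condensation of commercial 4-benzyloxy-3,5-dimethoxybenzaldehyde with dimethyl succinate (NaOMe, MeOH, reflux) would give (E)-4-(4-benzyloxy-3,5-dimethoxyphenyl)-3-(methoxycarbonyl)but-3-enoic acid F1. Asymmetric hydrogenation with [Rh(cod)2]BF4 and a chiral bisphosphine of the DuPhos type (ligand antipode chosen for the R acid; H2, MeOH) would give (3R)-4-(4-benzyloxy-3,5-dimethoxyphenyl)-3-(methoxycarbonyl)butanoic acid F2. Its potassium salt would be reduced at the ester with Ca(BH4)2 (CaCl2, NaBH4, EtOH) to (3R)-3-(4-benzyloxy-3,5-dimethoxybenzyl)-4-hydroxybutanoic acid F3, which on acidification should close to (4R)-4-(4-benzyloxy-3,5-dimethoxybenzyl)oxolan-2-one F4. Its lithium enolate (LiN(SiMe3)2, THF, −78 °C) would be alkylated by 2 anti to the C4 substituent to give (3R,4R)-3-(4-benzyloxy-3-methoxybenzyl)-4-(4-benzyloxy-3,5-dimethoxybenzyl)oxolan-2-one F5. Hydrogenolysis under the conditions of step 8 would remove both benzyl ethers and give 13.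

Step 7. Equilibration may stall at a mixture of C3 epimers, or the phenolate formed with DBU may slow enolisation. The fallback sets C3 by kinetic, substrate-controlled alkylation instead of equilibration; it sets out from sulfone 7 (with bromide 2) and comes back at 13. Commercial methyl 4-oxobutanoate and 7 under the conditions of step 5 would give methyl (3R)-3-formyl-4-(4-hydroxy-3,5-dimethoxyphenyl)butanoate F6. NaBH4 in MeOH would give methyl (3R)-4-hydroxy-3-(4-hydroxy-3,5-dimethoxybenzyl)butanoate F7, which with p-TsOH·H2O should close to (4R)-4-(4-hydroxy-3,5-dimethoxybenzyl)oxolan-2-one F8. O-Benzylation (benzyl bromide, K2CO3, acetone) would give the lactone F4 described above, and enolate alkylation with 2 followed by hydrogenolysis would proceed through F5 to 13 as before.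

Step 4. Acid-induced self-condensation of the labile syringyl alcohol to diarylmethanes may outrun capture by sulfinate. The fallback avoids acid, sets out from 6 and comes back at quinone methide 8 in step 5. Acylation of the primary hydroxyl with immobilised Candida antarctica lipase B and vinyl acetate in tert-butyl methyl ether at rt would give 4-hydroxy-3,5-dimethoxybenzyl acetate F9, which should lose acetate to 8 under the base of step 5.

**Further compounds**

F1 | step 5 | (E)-4-(4-benzyloxy-3,5-dimethoxyphenyl)-3-(methoxycarbonyl)but-3-enoic acid | OC(=O)C/C(C(=O)OC)=C\c1cc(OC)c(OCc2ccccc2)c(OC)c1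
F2 | step 5 | (3R)-4-(4-benzyloxy-3,5-dimethoxyphenyl)-3-(methoxycarbonyl)butanoic acid | COC(=O)[C@@H](CC(=O)O)Cc1cc(OC)c(OCc2ccccc2)c(OC)c1
F3 | step 5 | (3R)-3-(4-benzyloxy-3,5-dimethoxybenzyl)-4-hydroxybutanoic acid | OC[C@@H](CC(=O)O)Cc1cc(OC)c(OCc2ccccc2)c(OC)c1
F4 | step 5 | (4R)-4-(4-benzyloxy-3,5-dimethoxybenzyl)oxolan-2-one | O=C1OC[C@H](Cc2cc(OC)c(OCc3ccccc3)c(OC)c2)C1
F5 | step 5 | (3R,4R)-3-(4-benzyloxy-3-methoxybenzyl)-4-(4-benzyloxy-3,5-dimethoxybenzyl)oxolan-2-one | COc1cc(C[C@H]2C(=O)OC[C@@H]2Cc2cc(OC)c(OCc3ccccc3)c(OC)c2)ccc1OCc1ccccc1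
F6 | step 7 | methyl (3R)-3-formyl-4-(4-hydroxy-3,5-dimethoxyphenyl)butanoate | COC(=O)C[C@H](C=O)Cc1cc(OC)c(O)c(OC)c1
F7 | step 7 | methyl (3R)-4-hydroxy-3-(4-hydroxy-3,5-dimethoxybenzyl)butanoate | COC(=O)C[C@H](CO)Cc1cc(OC)c(O)c(OC)c1
F8 | step 7 | (4R)-4-(4-hydroxy-3,5-dimethoxybenzyl)oxolan-2-one | O=C1OC[C@H](Cc2cc(OC)c(O)c(OC)c2)C1
F9 | step 4 | 4-hydroxy-3,5-dimethoxybenzyl acetate | CC(=O)OCc1cc(OC)c(O)c(OC)c1
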